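## Retrosynthetic overview

1. Locants: C1–C10 = the trans-decalin (C4 = C(CH3)(CH2OH) with C18 = CH2OH; C10 = C–CH3), C8 = quaternary bridgehead, C9=C11 = the alkene, C12 = bridgehead CH, C13–C14 = CH2CH2, C15 = CHOH bridge, C16 = C(OH), C17 = CH2OAc.
2. Enabling feature: the six-membered ring C8–C14–C13–C16–C12–C15 carries oxygen on C15 and C16, both bonded to C12, so it is a reduced 3-methoxyphenol. Its ortho carbons C8 and C12 are spanned by C9–C11, so the bicyclo[3.2.1]octene (that ring plus the five-membered ring C8–C9–C11–C12–C15) is the [5+2] adduct of a phenoxonium ion and a two-carbon enol ether. The C8–C9 bond made by this cycloaddition also closes ring B.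
3. Disconnections after the key step, backwards: C17–OAc from a C16 spiro-epoxide (from the C16 ketone); C9=C11 by dehydration of a C9 carbinol (the enol ether oxygen); C15–OH from the bridging ketone.
4. Precursor: ring A with a C5 CH2CH2-aryl arm and a C10 1-(benzyloxy)vinyl group. It comes from dehydroabietic acid by oxidative excision of the aromatic ring (C8–C9 cleaved, C4/C5/C10 kept), decarboxylative arylation at C7 and ester methylenation at C9.
5. Ring order: ring A (chiral pool) → ring B, the five-membered ring and the bicyclic framework with ring D in one step (step 10) → oxidation-level and functional-group adjustment.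

Key step: step 10

Remark: (+)-dehydroabietic acid and 2-iodo-5-methoxyphenol are taken as catalogue compounds; the C9 stereocentre made in step 10 is temporary and is removed in step 14.

## Route

Step 1
Reactants: 1 (+)-dehydroabietic acid
Product: 2 dehydroabietinol (abieta-8,11,13-trien-18-ol; C4, C5, C10 as in 1)
Conditions: LiAlH4, THF, 0 °C to reflux; aqueous NaOH work-up
Reagents that add atoms: none
Why: LiAlH4 reduction of the hindered C18 carboxylic acid should give the neopentyl primary alcohol without touching the arene or any stereocentre.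

Step 2
Reactants: 2 dehydroabietinol
Product: 3 18-O-triisopropylsilyl dehydroabietinol
Conditions: TIPSCl, imidazole, DMF, 40 °C
Reagents that add atoms: triisopropylsilyl chloride, CC(C)[Si](Cl)(C(C)C)C(C)C
Why: Routine silylation of a primary alcohol gives a TIPS ether that should survive RuO4, the organozinc and titanium reagents, mild base and the buffered oxidation of step 10.

Step 3
Reactants: 3 18-O-triisopropylsilyl dehydroabietinol
Product: 4 ring-A diacid (C5 arm CH2CH2CO2H = C6–C7–C8; C10 carries CO2H = C9; C4, C5, C10 as in 1)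
Conditions: RuCl3·xH2O (5 mol%), NaIO4 (excess), CCl4/MeCN/H2O, rt
Reagents that add atoms: sodium periodate, [Na+].[O-]I(=O)(=O)=O; water, O
Why: RuO4 generated in situ degrades the trialkylbenzene ring (oxidative arene degradation to carboxylic acids), so C8 and C9 remain as CO2H groups, the C8–C9 bond is cut, and C4, C5 and C10 are kept because no bond at these centres is broken.

Step 4
Reactants: 4 ring-A diacid
Product: 5 mono N-acyloxyphthalimide at the C8 carboxyl (C9 acid free)
Conditions: N-hydroxyphthalimide (1.05 equiv), N,N'-diisopropylcarbodiimide (1.05 equiv), DMAP (5 mol%), CH2Cl2, 0 °C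
Reagents that add atoms: N-hydroxyphthalimide, O=C1c2ccccc2C(=O)N1O
Why: In this carbodiimide (Steglich-type) esterification only the unhindered primary C8 acid should acylate N-hydroxyphthalimide, the α-quaternary C9 acid being too shielded.

Step 5
Reactants: 5 mono N-acyloxyphthalimide
Product: 6 C9 benzyl ester of 5
Conditions: benzyl 2,2,2-trichloroacetimidate, CH2Cl2/cyclohexane, rt
Reagents that add atoms: benzyl 2,2,2-trichloroacetimidate, N=C(OCc1ccccc1)C(Cl)(Cl)Cl
Why: Imidate benzylation alkylates the carboxylate oxygen, so it is insensitive to the quaternary α-carbon and runs under near-neutral conditions that spare the redox-active ester.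

Step 6
Reactants: 7 2-iodo-5-methoxyphenol
Product: 8 tert-butyl(2-iodo-5-methoxyphenoxy)dimethylsilane
Conditions: TBSCl, imidazole, DMF, rt
Reagents that add atoms: tert-butyldimethylsilyl chloride, CC(C)(C)[Si](C)(C)Cl
Why: Routine phenol silylation protects the hydroxyl during zinc insertion, cross-coupling and methylenation.

Step 7
Reactants: 6 C9 benzyl ester with C8 N-acyloxyphthalimide; 8 tert-butyl(2-iodo-5-methoxyphenoxy)dimethylsilane
Product: 10 C7-aryl benzyl ester, via arylzinc iodide 9 (not isolated)
Conditions: 8, Zn dust, LiCl, THF, 50 °C; then 6, NiCl2·glyme (20 mol%), 4,4'-di-tert-butyl-2,2'-bipyridine (40 mol%), THF/DMF, rt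
Reagents that add atoms: none
Why: In this nickel-catalysed decarboxylative Negishi-type coupling of a redox-active ester, single-electron reduction, loss of CO2 and capture of the primary C7 radical at nickel should join the aryl ipso carbon (the new C8) to C7, while the hindered benzyl ester and the silyl ethers stay inert.

Step 8
Reactants: 10 C7-aryl benzyl ester
Product: 11 1-(benzyloxy)vinyl compound (C10–C9(OBn)=C11H2)
Conditions: Tebbe reagent Cp2Ti(CH2)(Cl)AlMe2, pyridine (cat.), THF/toluene, −40 °C to rt; aqueous NaOH work-up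
Reagents that add atoms: Tebbe reagent (written as titanocene methylidene with Me2AlCl), C=[Ti](C1C=CC=C1)C1C=CC=C1.C[Al](C)Cl
Why: Tebbe methylenation converts the ester C=O into C=CH2 through a titanaoxetane, giving the enol ether (C9=C11) without acid and without reaction at the aryl or alkyl silyl ethers.

Step 9
Reactants: 11 1-(benzyloxy)vinyl compound
Product: 12 free phenol (2-alkyl-5-methoxyphenol)
Conditions: K2CO3 (cat.), MeOH/THF, rt
Reagents that add atoms: none
Why: Base-catalysed methanolysis cleaves the aryl silyl ether much faster than the alkyl TIPS ether and leaves the acid-sensitive enol ether untouched.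

Step 10
Reactants: 12 free phenol
Product: 15 C9-benzyloxy tetracyclic enedione, via phenoxonium ion 13 (not isolated), via methyloxocarbenium cycloadduct 14 (not isolated)
Conditions: PhI(OAc)2 (1.1 equiv), 2,6-di-tert-butylpyridine, 1,1,1,3,3,3-hexafluoropropan-2-ol/CH2Cl2 (1:3), −40 to 0 °C; then aqueous NaHCO3
Reagents that add atoms: water, O
Why: PhI(OAc)2 oxidises the phenol by two electrons to phenoxonium ion 13, whose five-carbon cation C8–C14–C13–C16–C12 (capped by the C15 carbonyl) adds across the tethered enol ether in a cationic [5+2] cycloaddition of the perezone type, here in its oxidative-dearomatisation-induced intramolecular form, which is the closest known reaction: the nucleophilic CH2 (C11) bonds to C12, the ortho carbon between the two oxygenated carbons, and the benzyloxycarbenium carbon C9 that develops is captured by C8. Ring B is closed by the C8–C9 bond as a six-membered ring through a chair (6-exo-trig attack of the dienone carbon C8 on the C9 oxocarbenium carbon), the five-membered ring C8–C9–C11–C12–C15 is closed in the same event by the two new bonds on one face of the cation, and the O-methyl oxocarbenium ion 14 left on C16 is hydrolysed to the enone on work-up. C8 is controlled by C5 and C10: with the C5 arm and the C10–C9 bond equatorial on ring A, only one face of the cation lets ring B form as a chair with C10 exo on the new two-carbon bridge, which puts the C15 carbonyl bridge axial on ring B and syn to the C10 methyl as the target requires, whereas the other face needs a twist-boat ring B or an endo C10 that pushes ring A over the cation. C12 follows from C8 because both bonds form on the same face, and C9 (benzyloxy endo, C10 exo) is set by the same chair and removed later. The step needs site selectivity (C8/C12 against the free para carbon C13 and against closure on oxygen) and must outrun re-aromatisation and enol ether hydrolysis: the four-atom tether holds C9 over C8, the methoxy group on C16 stabilises the allyl cation that the [5+2] mode leaves behind, C8 cannot re-aromatise once bonded, and the fluorinated solvent with a hindered pyridine keeps the medium non-nucleophilic and non-acidic.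

Step 11
Reactants: 15 C9-benzyloxy tetracyclic enedione
Product: 16 C15 alcohol (hydroxyl on the face of the C9–C11 bridge)
Conditions: NaBH4, MeOH/CH2Cl2, −78 °C
Reagents that add atoms: none
Why: NaBH4 should reduce the strained, non-conjugated bridging ketone in preference to the enone, and because the face of C15 over the two-carbon bridge is blocked by the exo C10 and its axial methyl, hydride should enter from the flat enone face and place the hydroxyl toward the C9–C11 bridge as in the target.

Step 12
Reactants: 16 C15 alcohol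
Product: 17 C15 tert-butyldimethylsilyl ether
Conditions: TBSOTf, 2,6-lutidine, CH2Cl2, 0 °C to rt
Reagents that add atoms: tert-butyldimethylsilyl trifluoromethanesulfonate, CC(C)(C)[Si](C)(C)OS(=O)(=O)C(F)(F)F
Why: Silylation masks the C15 hydroxyl so that the β-hydroxy ketone cannot open by retro-aldol cleavage under the basic ylide conditions of step 15.

Step 13
Reactants: 17 C15 silyl ether
Product: 18 9α-hydroxy 16-ketone (C13–C14 saturated)
Conditions: H2 (1 atm), Pd(OH)2/C, EtOAc, rt
Reagents that add atoms: none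
Why: Heterogeneous hydrogenation saturates the C13=C14 enone double bond and hydrogenolyses the tertiary benzyl ether in one operation without creating a stereocentre.

Step 14
Reactants: 18 9α-hydroxy 16-ketone
Product: 19 9(11)-ene 16-ketone
Conditions: SOCl2, pyridine, CH2Cl2, −30 to 0 °C
Reagents that add atoms: none
Why: This is the classical SOCl2/pyridine dehydration of tertiary 9-hydroxy steroids to 9(11)-alkenes, and because C8 and C10 are quaternary only C11 offers β-hydrogens (one syn-periplanar to the leaving group), so the 9(11)-alkene is the only possible product and its formation also relieves the 1,3-diaxial contact between the C10 methyl and C15.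

Step 15
Reactants: 19 9(11)-ene 16-ketone
Product: 20 C16 spiro-epoxide (CH2 syn to C15, oxygen equatorial)
Conditions: Me3S+ I−, KN(SiMe3)2, THF, 0 °C to rt
Reagents that add atoms: trimethylsulfonium iodide, C[S+](C)C.[I-]
Why: In this Corey–Chaykovsky epoxidation the small, irreversibly adding sulfonium ylide should attack the C16 ketone axially, from the face of the C15 hydrogen and anti to the C12–C11 bond, so that the new CH2 (C17) is syn to C15 and the oxygen equatorial as in the target.

Step 16
Reactants: 20 C16 spiro-epoxide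
Product: 21 15-O-TBS, 18-O-TIPS ether of Botryotin E
Conditions: CsOAc, AcOH, DMF, 80 °C
Reagents that add atoms: acetic acid (delivered as acetate by CsOAc, which is re-formed), CC(=O)O
Why: SN2 opening of the 2,2-disubstituted epoxide by acetate at the CH2 terminus should give the primary acetate and the tertiary alcohol directly with C16 untouched, acetic acid protonating the alkoxide before it can transacylate.

Step 17
Reactants: 21 bis-silyl ether of Botryotin E
Product: 22 Botryotin E
Conditions: HF·pyridine, pyridine, THF, 0 °C to rt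
Reagents that add atoms: none
Why: Buffered HF·pyridine should cleave both silyl ethers under conditions in which the primary acetate, the tertiary alcohol and the alkene are stable.

## Compound list

1 | (+)-dehydroabietic acid (abieta-8,11,13-trien-18-oic acid; 4β-CH3, 4α-CO2H, 5α-H, 10β-CH3) | CC(C)c1ccc2c(c1)CC[C@H]3[C@](C)(C(=O)O)CCC[C@]23C | starting material
2 | dehydroabietinol (abieta-8,11,13-trien-18-ol; centres as in 1) | CC(C)c1ccc2c(c1)CC[C@H]3[C@](C)(CO)CCC[C@]23C | intermediate
3 | 18-O-triisopropylsilyl dehydroabietinol | CC(C)c1ccc2c(c1)CC[C@H]3[C@](C)(CO[Si](C(C)C)(C(C)C)C(C)C)CCC[C@]23C | intermediate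
4 | ring-A diacid: 4β-CH3/4α-CH2OTIPS, 5α-H with equatorial CH2CH2CO2H (C6–C7–C8), 10β-CH3 with CO2H (C9) | OC(=O)CC[C@H]1[C@](C)(CO[Si](C(C)C)(C(C)C)C(C)C)CCC[C@]1(C)C(=O)O | intermediate
5 | mono N-acyloxyphthalimide of 4 at the C8 carboxyl | O=C1c2ccccc2C(=O)N1OC(=O)CC[C@H]3[C@](C)(CO[Si](C(C)C)(C(C)C)C(C)C)CCC[C@]3(C)C(=O)O | intermediate
6 | C9 benzyl ester of 5 | O=C1c2ccccc2C(=O)N1OC(=O)CC[C@H]3[C@](C)(CO[Si](C(C)C)(C(C)C)C(C)C)CCC[C@]3(C)C(=O)OCc4ccccc4 | intermediate
7 | 2-iodo-5-methoxyphenol | Oc1cc(OC)ccc1I | starting material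
8 | tert-butyl(2-iodo-5-methoxyphenoxy)dimethylsilane | COc1ccc(I)c(O[Si](C)(C)C(C)(C)C)c1 | intermediate
9 | [2-(tert-butyldimethylsilyloxy)-4-methoxyphenyl]zinc iodide | COc1ccc([Zn]I)c(O[Si](C)(C)C(C)(C)C)c1 | intermediate
10 | benzyl ester with C5 arm CH2CH2–Ar (Ar = 2-TBSO-4-methoxyphenyl, ipso carbon = C8) | COc1ccc(CC[C@H]2[C@](C)(CO[Si](C(C)C)(C(C)C)C(C)C)CCC[C@]2(C)C(=O)OCc3ccccc3)c(O[Si](C)(C)C(C)(C)C)c1 | intermediate
11 | 1-(benzyloxy)vinyl compound (C10–C9(OBn)=C11H2), otherwise as 10 | COc1ccc(CC[C@H]2[C@](C)(CO[Si](C(C)C)(C(C)C)C(C)C)CCC[C@]2(C)C(=C)OCc3ccccc3)c(O[Si](C)(C)C(C)(C)C)c1 | intermediate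
12 | free phenol of 11 (2-alkyl-5-methoxyphenol) | COc1ccc(CC[C@H]2[C@](C)(CO[Si](C(C)C)(C(C)C)C(C)C)CCC[C@]2(C)C(=C)OCc3ccccc3)c(O)c1 | intermediate
13 | phenoxonium ion of 12 (C15=O; cation over C8, C13, C12) | COC1=CC(=O)[C+](CC[C@H]2[C@](C)(CO[Si](C(C)C)(C(C)C)C(C)C)CCC[C@]2(C)C(=C)OCc3ccccc3)C=C1 | intermediate
14 | O-methyl oxocarbenium cycloadduct (C16=O+CH3) | C[O+]=C1C=C[C@]23CC[C@H]4[C@](C)(CO[Si](C(C)C)(C(C)C)C(C)C)CCC[C@]4(C)[C@@]2(OCc5ccccc5)C[C@H]1C3=O | intermediate
15 | tetracyclic enedione: rings A/B trans, C8 quaternary with C15 on the β face, 9α-OBn, C15=O bridge, C16=O conjugated with C13=C14, 18-OTIPS | O=C1C=C[C@]23CC[C@H]4[C@](C)(CO[Si](C(C)C)(C(C)C)C(C)C)CCC[C@]4(C)[C@@]2(OCc5ccccc5)C[C@H]1C3=O | intermediate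
16 | C15 alcohol of 15 (OH toward the C9–C11 bridge) | O=C1C=C[C@]23CC[C@H]4[C@](C)(CO[Si](C(C)C)(C(C)C)C(C)C)CCC[C@]4(C)[C@@]2(OCc5ccccc5)C[C@H]1[C@H]3O | intermediate
17 | 15-O-TBS ether of 16 | O=C1C=C[C@]23CC[C@H]4[C@](C)(CO[Si](C(C)C)(C(C)C)C(C)C)CCC[C@]4(C)[C@@]2(OCc5ccccc5)C[C@H]1[C@H]3O[Si](C)(C)C(C)(C)C | intermediate
18 | 9α-hydroxy 16-ketone, 15-OTBS, 18-OTIPS | O=C1CC[C@]23CC[C@H]4[C@](C)(CO[Si](C(C)C)(C(C)C)C(C)C)CCC[C@]4(C)[C@@]2(O)C[C@H]1[C@H]3O[Si](C)(C)C(C)(C)C | intermediate
19 | 9(11)-ene 16-ketone, 15-OTBS, 18-OTIPS | O=C1CC[C@]23CC[C@H]4[C@](C)(CO[Si](C(C)C)(C(C)C)C(C)C)CCC[C@]4(C)C2=C[C@H]1[C@H]3O[Si](C)(C)C(C)(C)C | intermediate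
20 | C16 spiro-epoxide of 19 (CH2 syn to C15, oxygen equatorial) | O1C[C@]12CC[C@]34CC[C@H]5[C@](C)(CO[Si](C(C)C)(C(C)C)C(C)C)CCC[C@]5(C)C3=C[C@H]2[C@H]4O[Si](C)(C)C(C)(C)C | intermediate
21 | 15-O-TBS, 18-O-TIPS ether of Botryotin E | CC(=O)OC[C@@]1(O)CC[C@]23CC[C@H]4[C@](C)(CO[Si](C(C)C)(C(C)C)C(C)C)CCC[C@]4(C)C2=C[C@H]1[C@H]3O[Si](C)(C)C(C)(C)C | intermediate
22 | Botryotin E | CC(=O)OC[C@@]1(O)CC[C@]23CC[C@H]4[C@](C)(CO)CCC[C@]4(C)C2=C[C@H]1[C@H]3O | target

## Step count and risks

Total steps: 17. Longest linear sequence: 16 (steps 1–5 and 7–17); step 6 prepares the aryl partner.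

Steps most likely to fail:

1. Step 10. What may go wrong: capture of the phenoxonium ion by solvent or acetate at the free para carbon, hydrolysis of the enol ether before it reacts, re-aromatisation by proton loss from C12 after the first bond instead of closure onto C8, or insufficient face selectivity. The fallback sets out from 6 and returns at 18. It moves to the 4,5-dimethoxyphenol class, for which phenoxonium–alkene [5+2] cycloadditions are best established, because the para methoxy group stabilises the cation as a quinone-monoketal-type ion and blocks C13. 3,4-Dimethoxyphenol would be iodinated with N-iodosuccinimide to 2-iodo-4,5-dimethoxyphenol F1 and silylated to its TBS ether F2. Zinc insertion would give arylzinc iodide F3, which is coupled with 6 as in step 7 to the dimethoxyaryl benzyl ester F4. Tebbe methylenation would give enol ether F5, and K2CO3/MeOH the phenol F6. Oxidation (PhI(OAc)2 in the fluorinated solvent with hindered base, or constant-current anodic oxidation in MeOH) should give the 13-methoxy enedione F7. NaBH4, TBSOTf and H2 over Pd(OH)2/C, as in steps 11–13, would give the C15 alcohol F8, its silyl ether F9 and the 13-methoxy 9-hydroxy 16-ketone F10. SmI2 (THF/MeOH) then removes the α-methoxy group to rejoin the route at 18.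

2. Step 3. What may go wrong: oxidation of the benzylic CH2 (C7) and of the isopropyl methine before the ring is consumed, or slow ring degradation with loss of the silyl ether. The fallback sets out from 3 and returns at 4. Birch reduction (Li, liquid NH3, t-BuOH, THF) should give the 8,12-diene F11. Ozonolysis with oxidative work-up would cleave both double bonds to the β-keto acid F12, which loses CO2 to the triketone F13 (C9 methyl ketone; C8 ketone within a 1,3-diketone). NaOBr (haloform cleavage of the methyl ketone and of the 1,3-diketone) would then give diacid 4.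

3. Step 15. What may go wrong: addition of the ylide from the wrong face of the C16 ketone, or enolisation instead of addition. The fallback sets out from 19 and returns at 21. Wittig methylenation (Ph3P=CH2) would give the 16-methylene compound F14. OsO4 with N-methylmorpholine N-oxide should dihydroxylate the exocyclic alkene from the equatorial face to diol F15; the 9(11)-alkene, flanked by two quaternary carbons, should not react. Acetylation of the primary hydroxyl only (Ac2O, pyridine, 0 °C) would give 21.

Further compounds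
F1 | step 10 | 2-iodo-4,5-dimethoxyphenol | COc1cc(O)c(I)cc1OC
F2 | step 10 | tert-butyl(2-iodo-4,5-dimethoxyphenoxy)dimethylsilane | COc1cc(O[Si](C)(C)C(C)(C)C)c(I)cc1OC
F3 | step 10 | [2-(tert-butyldimethylsilyloxy)-4,5-dimethoxyphenyl]zinc iodide | COc1cc(O[Si](C)(C)C(C)(C)C)c([Zn]I)cc1OC
F4 | step 10 | dimethoxyaryl analogue of 10 (benzyl ester) | COc1cc(O[Si](C)(C)C(C)(C)C)c(CC[C@H]2[C@](C)(CO[Si](C(C)C)(C(C)C)C(C)C)CCC[C@]2(C)C(=O)OCc3ccccc3)cc1OC
F5 | step 10 | dimethoxyaryl analogue of 11 (benzyl enol ether) | COc1cc(O[Si](C)(C)C(C)(C)C)c(CC[C@H]2[C@](C)(CO[Si](C(C)C)(C(C)C)C(C)C)CCC[C@]2(C)C(=C)OCc3ccccc3)cc1OC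
F6 | step 10 | dimethoxyaryl analogue of 12 (2-alkyl-4,5-dimethoxyphenol) | COc1cc(O)c(CC[C@H]2[C@](C)(CO[Si](C(C)C)(C(C)C)C(C)C)CCC[C@]2(C)C(=C)OCc3ccccc3)cc1OC
F7 | step 10 | 13-methoxy analogue of 15 | O=C1C(OC)=C[C@]23CC[C@H]4[C@](C)(CO[Si](C(C)C)(C(C)C)C(C)C)CCC[C@]4(C)[C@@]2(OCc5ccccc5)C[C@H]1C3=O
F8 | step 10 | 13-methoxy analogue of 16 | O=C1C(OC)=C[C@]23CC[C@H]4[C@](C)(CO[Si](C(C)C)(C(C)C)C(C)C)CCC[C@]4(C)[C@@]2(OCc5ccccc5)C[C@H]1[C@H]3O
F9 | step 10 | 13-methoxy analogue of 17 | O=C1C(OC)=C[C@]23CC[C@H]4[C@](C)(CO[Si](C(C)C)(C(C)C)C(C)C)CCC[C@]4(C)[C@@]2(OCc5ccccc5)C[C@H]1[C@H]3O[Si](C)(C)C(C)(C)C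
F10 | step 10 | 13-methoxy analogue of 18 (C13 epimers) | O=C1C(OC)C[C@]23CC[C@H]4[C@](C)(CO[Si](C(C)C)(C(C)C)C(C)C)CCC[C@]4(C)[C@@]2(O)C[C@H]1[C@H]3O[Si](C)(C)C(C)(C)C
F11 | step 3 | 18-O-triisopropylsilyl abieta-8,12-dien-18-ol | CC(C)C1=CCC2=C(C1)CC[C@H]3[C@](C)(CO[Si](C(C)C)(C(C)C)C(C)C)CCC[C@]23C
F12 | step 3 | β-keto acid from ozonolysis (C9 ketone, C12 acid; C8 and C13 ketones) | CC(C)C(=O)CC(=O)CC[C@H]1[C@](C)(CO[Si](C(C)C)(C(C)C)C(C)C)CCC[C@]1(C)C(=O)CC(O)=O
F13 | step 3 | triketone (C9 methyl ketone; C8/C13 1,3-diketone) | CC(C)C(=O)CC(=O)CC[C@H]1[C@](C)(CO[Si](C(C)C)(C(C)C)C(C)C)CCC[C@]1(C)C(C)=O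
F14 | step 15 | 16-methylene compound from 19 | C=C1CC[C@]23CC[C@H]4[C@](C)(CO[Si](C(C)C)(C(C)C)C(C)C)CCC[C@]4(C)C2=C[C@H]1[C@H]3O[Si](C)(C)C(C)(C)C
F15 | step 15 | 16,17-diol (15-OTBS, 18-OTIPS) | OC[C@@]1(O)CC[C@]23CC[C@H]4[C@](C)(CO[Si](C(C)C)(C(C)C)C(C)C)CCC[C@]4(C)C2=C[C@H]1[C@H]3O[Si](C)(C)C(C)(C)C
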